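**Plan**
- Retrosynthesis: the ring B allylic alcohol is taken back through the cinnamate ester (C7'=C8') to an aryl aldehyde, the 4-O-methyl group of ring A is removed, and the C8–O4' ether and the C7–OH bond are then cut together, giving 4-propenylsyringol 1 and syringaldehyde 2.
- Forward: oxidative radical cross-coupling of 1 and 2, with hydration of the ring A quinone methide, joins the two halves (no ring is formed); phenol methylation, two-carbon olefination and ester reduction follow.
- Enabling feature: the C8–O4' aryl ether sits next to the C7 carbinol, and C3/C5 of rings A and B all carry methoxy groups, so the two phenoxyl radicals can join only through C8 and O4'.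
- Stereochemistry: C7 (R) and C8 (R) are both set in the coupling/hydration step inside a dirigent protein pocket; the E alkene comes from the Horner–Wadsworth–Emmons reaction.

Key step: step 1

Assumption: 1 is used as the pure E isomer, and a dirigent protein variant selective for the 8-O-4' cross-coupling is taken to be available from screening of natural and engineered dirigent proteins.

**Step 1**
Reactants: 1 (E)-2,6-dimethoxy-4-(prop-1-en-1-yl)phenol (4-propenylsyringol); 2 4-hydroxy-3,5-dimethoxybenzaldehyde (syringaldehyde)
Product: 4 4-{[(1R,2R)-1-hydroxy-1-(4-hydroxy-3,5-dimethoxyphenyl)propan-2-yl]oxy}-3,5-dimethoxybenzaldehyde, via ring A quinone methide 3 (not isolated)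
Conditions: (NH4)2S2O8 (1.0 equiv, slow addition), dirigent protein variant (substoichiometric), 2 (5 equiv), 1 fed slowly, MES buffer pH 6.0/acetone 9:1, 25 °C
Reagents that add atoms: water, O
Why: Proposed new method: peroxydisulfate takes one electron from each phenol, the radical of 1 carries spin density at C8 and the radical of 2 has C1', C3' and C5' substituted and can bond only through O4', so radical–radical coupling forms C8–O4' and gives quinone methide 3, which rearomatises by 1,6-addition of water at C7. The closest known reaction types are the Ag2O- or peroxidase/H2O2-mediated 8-O-4' couplings of 1 with itself, which give racemic erythro/threo mixtures, and the (NH4)2S2O8-driven 8-8' coupling of coniferyl alcohol radicals on a dirigent protein, which gives one enantiomer and shows that such a pocket can fix the mutual orientation of two phenoxyl radicals and guide the trapping of the quinone methide. No ring is closed. C8 (R) is to be controlled by the protein pocket, which should expose one enantiotopic face of the propenyl terminus to the bound oxygen radical, and C7 (R, threo) by the same pocket, which should hold 3 in the conformation reached at coupling and leave only one face of C7 open to water. Cross- over homo-coupling should be secured by the excess of the long-lived radical of 2 and the slow feed of 1, and O- over C-coupling by the methoxy groups at C3 and C5 of both rings together with the formyl group at C1' of ring B.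

**Step 2**
Reactants: 4 4-{[(1R,2R)-1-hydroxy-1-(4-hydroxy-3,5-dimethoxyphenyl)propan-2-yl]oxy}-3,5-dimethoxybenzaldehyde
Product: 5 4-{[(1R,2R)-1-hydroxy-1-(3,4,5-trimethoxyphenyl)propan-2-yl]oxy}-3,5-dimethoxybenzaldehyde
Conditions: MeI (1.5 equiv), K2CO3 (2 equiv), DMF, 25 °C
Reagents that add atoms: iodomethane, CI
Why: Williamson etherification, in which K2CO3 ionises only the ring A phenol for SN2 methylation, while the secondary C7 alcohol stays neutral and the non-enolisable aldehyde and both stereocentres are untouched.

**Step 3**
Reactants: 5 4-{[(1R,2R)-1-hydroxy-1-(3,4,5-trimethoxyphenyl)propan-2-yl]oxy}-3,5-dimethoxybenzaldehyde; 6 triethyl phosphonoacetate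
Product: 7 ethyl (E)-3-(4-{[(1R,2R)-1-hydroxy-1-(3,4,5-trimethoxyphenyl)propan-2-yl]oxy}-3,5-dimethoxyphenyl)prop-2-enoate
Conditions: LiCl, DBU, MeCN, 0 °C to 25 °C
Reagents that add atoms: none
Why: Horner–Wadsworth–Emmons olefination under Masamune–Roush conditions, in which the lithium-chelated stabilised phosphonate anion adds reversibly to the aryl aldehyde and eliminates to the E cinnamate, the amine base being too weak to ionise the C7 hydroxyl, so the neighbouring aryl ether and both stereocentres are not disturbed.

**Step 4**
Reactants: 7 ethyl (E)-3-(4-{[(1R,2R)-1-hydroxy-1-(3,4,5-trimethoxyphenyl)propan-2-yl]oxy}-3,5-dimethoxyphenyl)prop-2-enoate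
Product: 8 (1R,2R)-2-{4-[(E)-3-hydroxyprop-1-en-1-yl]-2,6-dimethoxyphenoxy}-1-(3,4,5-trimethoxyphenyl)propan-1-ol
Conditions: i-Bu2AlH (3.5 equiv), CH2Cl2, −78 °C; aqueous potassium sodium tartrate work-up
Reagents that add atoms: none
Why: Hydride reduction of an α,β-unsaturated ester by i-Bu2AlH, which after one equivalent is spent on the C7 hydroxyl should reduce the ester carbonyl in 1,2-fashion to the allylic alcohol at low temperature, leaving the E alkene, the aryl ethers and both stereocentres intact, with a neutral work-up that avoids ionisation at the benzylic C7.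

**Compound list**
1 | (E)-2,6-dimethoxy-4-(prop-1-en-1-yl)phenol (4-propenylsyringol) | C/C=C/c1cc(OC)c(O)c(OC)c1 | starting material
2 | 4-hydroxy-3,5-dimethoxybenzaldehyde (syringaldehyde) | COc1cc(C=O)cc(OC)c1O | starting material
3 | 4-{[(2R)-1-(3,5-dimethoxy-4-oxocyclohexa-2,5-dien-1-ylidene)propan-2-yl]oxy}-3,5-dimethoxybenzaldehyde (ring A quinone methide) | C[C@@H](Oc1c(OC)cc(C=O)cc1OC)C=C1C=C(OC)C(=O)C(OC)=C1 | intermediate
4 | 4-{[(1R,2R)-1-hydroxy-1-(4-hydroxy-3,5-dimethoxyphenyl)propan-2-yl]oxy}-3,5-dimethoxybenzaldehyde | COc1cc([C@@H](O)[C@@H](C)Oc2c(OC)cc(C=O)cc2OC)cc(OC)c1O | intermediate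
5 | 4-{[(1R,2R)-1-hydroxy-1-(3,4,5-trimethoxyphenyl)propan-2-yl]oxy}-3,5-dimethoxybenzaldehyde | COc1cc([C@@H](O)[C@@H](C)Oc2c(OC)cc(C=O)cc2OC)cc(OC)c1OC | intermediate
6 | triethyl phosphonoacetate | CCOC(=O)CP(=O)(OCC)OCC | starting material
7 | ethyl (E)-3-(4-{[(1R,2R)-1-hydroxy-1-(3,4,5-trimethoxyphenyl)propan-2-yl]oxy}-3,5-dimethoxyphenyl)prop-2-enoate | COc1cc([C@@H](O)[C@@H](C)Oc2c(OC)cc(/C=C/C(=O)OCC)cc2OC)cc(OC)c1OC | intermediate
8 | (1R,2R)-2-{4-[(E)-3-hydroxyprop-1-en-1-yl]-2,6-dimethoxyphenoxy}-1-(3,4,5-trimethoxyphenyl)propan-1-ol (7R,8R in neolignan numbering) | COc1cc([C@@H](O)[C@@H](C)Oc2c(OC)cc(/C=C/CO)cc2OC)cc(OC)c1OC | target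

Total step count: 4
Longest linear sequence: 4 steps (1 → 4 → 5 → 7 → 8)

**Steps most likely to fail**

1. Step 1 (proposed new method). The radicals may couple in free solution faster than inside the protein pocket. Facial selection at C8 and the threo delivery of water would then be lost, and self-coupling of 1 could overtake the cross-coupling. The fallback uses known chiral-pool and chelation-control chemistry; it sets out from 2 and comes back to the route at 5. Mitsunobu etherification of 2 with methyl (S)-lactate (PPh3, DIAD, THF) should give, with inversion, methyl (R)-2-(4-formyl-2,6-dimethoxyphenoxy)propanoate F1. HC(OMe)3 and TsOH in MeOH should mask the aldehyde as methyl (R)-2-[4-(dimethoxymethyl)-2,6-dimethoxyphenoxy]propanoate F2. i-Bu2AlH in toluene at −78 °C should stop at (R)-2-[4-(dimethoxymethyl)-2,6-dimethoxyphenoxy]propanal F3, which is used at once. Addition of 3,4,5-trimethoxyphenylmagnesium bromide with MgBr2·OEt2 (CH2Cl2/THF, −78 °C) should follow the Cram chelate model and give the threo alcohol (1R,2R)-2-[4-(dimethoxymethyl)-2,6-dimethoxyphenoxy]-1-(3,4,5-trimethoxyphenyl)propan-1-ol F4. Pyridinium p-toluenesulfonate in aqueous acetone should then free the aldehyde to give 5, after which steps 3 and 4 follow unchanged.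

2. Step 4. With the C7 hydroxyl bound to aluminium, the reduction may stall at the aldehyde stage or drift into conjugate reduction. The Lewis-acidic aluminium alkoxide could also ionise the electron-rich benzylic C7 and erode its configuration. The fallback avoids the ester and the aluminium hydride; it sets out from 5 and comes back at 8. Wittig formyl-olefination of 5 with Ph3P=CHCHO (toluene, 80 °C) should give (E)-3-(4-{[(1R,2R)-1-hydroxy-1-(3,4,5-trimethoxyphenyl)propan-2-yl]oxy}-3,5-dimethoxyphenyl)prop-2-enal F5. Luche reduction (NaBH4, CeCl3·7H2O, MeOH, 0 °C) should then reduce only the carbonyl group and give 8.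

3. Step 3. Addition of the phosphonate anion to the electron-rich aldehyde may be slow. That leaves time for base-induced events at the C7 hydroxyl, such as migration of ring B from O8 to O7 or epoxide formation with loss of the ring B phenoxide, and E selectivity could be incomplete. The fallback changes the olefination to an amine-catalysed condensation; it sets out from 5 and comes back at 7. Knoevenagel–Doebner reaction of 5 with ethyl hydrogen malonate (pyridine, catalytic piperidine, 90 °C) should activate the aldehyde as its iminium ion and, after decarboxylative elimination, give the E ester 7 directly. This path makes no compound outside the list (entry F0).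

**Further compounds**
F1 | step 1 | methyl (R)-2-(4-formyl-2,6-dimethoxyphenoxy)propanoate | COC(=O)[C@@H](C)Oc1c(OC)cc(C=O)cc1OC
F2 | step 1 | methyl (R)-2-[4-(dimethoxymethyl)-2,6-dimethoxyphenoxy]propanoate | COC(=O)[C@@H](C)Oc1c(OC)cc(C(OC)OC)cc1OC
F3 | step 1 | (R)-2-[4-(dimethoxymethyl)-2,6-dimethoxyphenoxy]propanal | O=C[C@@H](C)Oc1c(OC)cc(C(OC)OC)cc1OC
F4 | step 1 | (1R,2R)-2-[4-(dimethoxymethyl)-2,6-dimethoxyphenoxy]-1-(3,4,5-trimethoxyphenyl)propan-1-ol | COc1cc([C@@H](O)[C@@H](C)Oc2c(OC)cc(C(OC)OC)cc2OC)cc(OC)c1OC
F5 | step 4 | (E)-3-(4-{[(1R,2R)-1-hydroxy-1-(3,4,5-trimethoxyphenyl)propan-2-yl]oxy}-3,5-dimethoxyphenyl)prop-2-enal | COc1cc([C@@H](O)[C@@H](C)Oc2c(OC)cc(/C=C/C=O)cc2OC)cc(OC)c1OC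
F0 | step 3 | none | none
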